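**Plan**
1. Retrosynthetic cuts, in order: (a) the C2→C10 hydrogen shift and the cyclohexene bonds C14–C15' and C2–C4' (Diels–Alder) lead back to an upper 5β-H guaianolide dienone and dehydrozaluzanin C; (b) the upper unit's methylenes, C3 ketone and lactone are taken back to a bicyclic 4-silyloxy 6-ketone; (c) its bonds C1–C5 and C7–C8 are cut together to an acyclic epoxy diketone.
2. Enabling feature: in the seven-membered ring C1–C10–C9–C8–C7–C6–C5 the oxygen-bearing C6 lies between C5 and C7 (a latent 2-oxyallyl unit). C10 carries an exocyclic carbon (a latent carbonyl, hence a 2-silyloxydiene C1=C10–C9=C8). The five-membered ring supplies the three-atom tether C2–C3–C4 from C1 to C5.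
3. Forward order: C10 chain → (4+3) cycloaddition closes the seven- and five-membered rings at once → acetate arm, reduction, trans-lactone → two exocyclic methylenes, α-methylene lactone, C3 ketone → dienone → Diels–Alder with the lower unit (spiro cyclohexene) → enone shift.
4. Stereochemistry: C4/C5 from a catalytic asymmetric enone epoxidation (C5 by inversion in the key step); C7 by enolate alkylation anti to C4; C6 by 4-hydroxyl-directed hydride delivery; the lower unit from dehydrocostus lactone; spiro C4' by α-face attack on its enone; C10 by proton return.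

Key step: step 5

Remarks before the steps:
- Guaiane numbering is used for the upper unit and primed numbers for the lower unit; α/β are as in the usual guaianolide drawing (H-7 α). The target SMILES has H-5 of the upper unit β (cis to H-6), while the lower unit has the dehydrocostus lactone configuration; this is why the upper unit is built de novo.
- Assumption: the (S)-BINOL lanthanum complex is taken to give the (3R,4S) epoxide in step 3; if the sense is opposite, the (R)-ligand is used with no other change.
- Assumption: C-1 of the upper unit is labile in steps 6 to 8 (α to the C-10 ketone) and ceases to be a stereocentre in step 15. It is drawn throughout as the 1β-H (cis-fused) epimer; the 1α-H epimer would be carried through in the same way.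

**Step 1**
Reactants: 1 glutaraldehyde; 2 vinylmagnesium bromide
Product: 3 6-vinyltetrahydropyran-2-ol (racemic lactol form of 5-hydroxyhept-6-enal)
Conditions: 2 (1.0 equiv), THF, −78 → 0 °C; then H2O
Reagents that add atoms: none
Why: Grignard mono-addition to a dialdehyde; the first magnesium alkoxide closes onto the second formyl group as a lactolate, which blocks a second addition, and the racemic carbinol centre is destroyed in step 4.

**Step 2**
Reactants: 3; 4 1-(triphenylphosphoranylidene)propan-2-one
Product: 6 (3E)-8-(triethylsilyloxy)deca-3,9-dien-2-one (racemic), via hydroxy enone 5 (not isolated)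
Conditions: toluene, 80 °C; then imidazole, Et3SiCl, CH2Cl2, 0 °C
Reagents that add atoms: chlorotriethylsilane, CC[Si](Cl)(CC)CC
Why: Wittig olefination of the open hydroxy aldehyde with a stabilised ylide gives the E-enone, and silylation in the same flask removes the free hydroxyl before it can close onto the enone (6-exo oxa-Michael).

**Step 3**
Reactants: 6
Product: 7 (3R,4S)-3,4-epoxy-8-(triethylsilyloxy)dec-9-en-2-one (trans epoxide; both C-8 epimers)
Conditions: La(O-iPr)3 (10 mol %), (S)-BINOL (10 mol %), Ph3As=O (10 mol %), t-BuOOH, 4 Å MS, THF, rt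
Reagents that add atoms: tert-butyl hydroperoxide, CC(C)(C)OO
Why: lanthanum–BINOL catalysed asymmetric nucleophilic epoxidation (Weitz–Scheffer type) of an (E)-alkyl methyl enone; the peroxide adds to one enone face under ligand control and closes to the trans epoxide, while the isolated vinyl group and the silyl ether should not react.

**Step 4**
Reactants: 7
Product: 9 (7S,8R)-7,8-epoxydec-1-ene-3,9-dione, via epoxy alcohol 8 (not isolated)
Conditions: AcOH/THF/H2O (3:1:1), rt; then Dess–Martin periodinane, CH2Cl2, 0 °C → rt
Reagents that add atoms: none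
Why: mild acid cleaves the secondary triethylsilyl ether and Dess–Martin oxidation turns the allylic alcohol into the vinyl ketone under neutral conditions that spare the epoxy ketone; both carbinol epimers converge.

**Step 5**
Reactants: 9
Product: 11 4β,10-bis(triethylsilyloxy)-11,12,13,14,15-pentanor-1β,5β-H-guai-9-en-6-one (cis-fused hexahydroazulenone), via bis(enol silane) 10 (not isolated)
Conditions: Et3SiOTf (2.3 equiv), Et3N (3 equiv), CH2Cl2, −78 → 0 °C, pentane filtration; then Et3SiOTf (0.1 equiv), CH2Cl2, −78 °C, Et3N quench
Reagents that add atoms: triethylsilyl trifluoromethanesulfonate, CC[Si](CC)(CC)OS(=O)(=O)C(F)(F)F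
Why: Et3SiOTf silylates the epoxide oxygen and the C5–O bond opens with participation of the adjacent enol silane (a 2-silyloxyallyl cation or its SN2-like equivalent); the tethered Z-2-silyloxydiene captures it at both ends, C1 to C5 and C8 to C7, and the silyl group on the C6 oxygen returns to triflate, which is the known silyl triflate-catalysed intramolecular (4+3) cycloaddition of epoxy enolsilanes with tethered dienes, run here with a more nucleophilic diene. The five-membered ring closes through the three-atom tether C2–C3–C4 (endo opening of the epoxide, fusion bond C1–C5) and the seven-membered ring by the (4+3) union, which in the stepwise limit is a Mukaiyama-type alkylation followed by a 7-endo-trig Mukaiyama–Michael closure to the same silyl enol ether. C5 is set by inversion at the epoxide carbon of the enantiopure trans epoxide, C4 keeps its epoxide configuration as the 4β-silyl ether, and C1 (compact transition state with the Z-dienol ether) is of no lasting consequence. The step needs ionisation at C5–O and not at C4–O, which conjugation with the enol silane secures, and closure of the second bond, which the cisoid diene held in reach by the tether and the low temperature should favour.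

**Step 6**
Reactants: 11; 12 methyl bromoacetate
Product: 14 methyl 4β-hydroxy-6,10-dioxo-13,14,15-trinor-1β,5β,7α-H-guaian-12-oate, via silylated keto ester 13 (not isolated)
Conditions: LiN(iPr)2 (1.1 equiv), THF, −78 °C; 12, DMPU, −78 → −40 °C; then 1 M HCl, THF, 0 °C → rt
Reagents that add atoms: none
Why: kinetic deprotonation at the CH2 side (C7) of the only free ketone and enolate alkylation anti to the pseudoaxial C5–C4 bond with its bulky silyloxy carbon should give the 5,7-trans ketone (7α-H); aqueous acid then removes the silyl ether and hydrolyses the silyl enol ether to the C10 ketone.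

**Step 7**
Reactants: 14
Product: 16 4β-hydroxy-10-oxo-13,14,15-trinor-1β,5β,7α-H-guaian-12,6α-olide, via anti diol ester 15 (not isolated)
Conditions: Me4NBH(OAc)3, MeCN/AcOH (1:1), −30 °C; then TsOH·H2O (cat.), CH2Cl2, rt
Reagents that add atoms: none
Why: Evans–Saksena reduction, in which the 4β-hydroxyl binds boron and delivers hydride within the molecule to the β face of the C6 ketone (1,3-anti diol, 6β-H) while the C10 ketone, lacking a β-hydroxyl, stays; the 6α-hydroxyl then lactonises onto the trans-disposed ester arm.

**Step 8**
Reactants: 16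
Product: 17 4,10-dioxo-13,14,15-trinor-1β,5β,7α-H-guaian-12,6α-olide
Conditions: Dess–Martin periodinane, CH2Cl2, 0 °C → rt
Reagents that add atoms: none
Why: Dess–Martin oxidation of the secondary alcohol under neutral, non-enolising conditions, so that C5 (now α to a ketone and β to the lactone oxygen) should neither epimerise nor eliminate.

**Step 9**
Reactants: 17
Product: 18 13-nor-1β,5β,7α-H-guaia-4(15),10(14)-dien-12,6α-olide
Conditions: Zn, CH2Br2, TiCl4, THF/CH2Cl2, 0 °C → rt
Reagents that add atoms: dibromomethane, BrCBr
Why: Takai–Lombardo methylenation converts both ketones into exocyclic methylenes without base, a method known to leave α-stereocentres and lactones untouched.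

**Step 10**
Reactants: 18
Product: 21 1β,5β,7α-H-guaia-4(15),10(14),11(13)-trien-12,6α-olide (1,5-di-epi-dehydrocostus lactone), via Mannich base 19 (not isolated), via methiodide 20 (not isolated)
Conditions: LiN(iPr)2, THF, −78 °C; CH2=NMe2+ I−, −78 → 0 °C; then MeI, MeOH, rt; then DBU, CH2Cl2, rt
Reagents that add atoms: N,N-dimethylmethyleneiminium iodide, C=[N+](C)C.[I-]
Why: Mannich reaction of the lactone lithium enolate with Eschenmoser's salt, quaternisation and E1cB loss of trimethylamine give the α-methylene lactone; the C11 centre of the two intermediates is of no consequence.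

**Step 11**
Reactants: 21
Product: 22 3β-hydroxy-1β,5β,7α-H-guaia-4(15),10(14),11(13)-trien-12,6α-olide
Conditions: SeO2 (0.5 equiv), t-BuOOH (2 equiv), CH2Cl2, rt
Reagents that add atoms: selenium dioxide, O=[Se]=O; tert-butyl hydroperoxide, CC(C)(C)OO
Why: Riley allylic hydroxylation (ene reaction, then [2,3] shift) of the 1,1-disubstituted C4=C15 alkene at the ring CH2 C3, the regiochemistry known for dehydrocostus lactone; oxygen should enter from the convex β face, and this centre is removed in step 12.

**Step 12**
Reactants: 22
Product: 23 3-oxo-1β,5β,7α-H-guaia-4(15),10(14),11(13)-trien-12,6α-olide (1,5-di-epi-dehydrozaluzanin C)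
Conditions: Dess–Martin periodinane, CH2Cl2, 0 °C → rt
Reagents that add atoms: none
Why: Dess–Martin oxidation of the allylic alcohol to the α-methylene ketone under neutral conditions that the two Michael acceptors tolerate.

**Step 13**
Reactants: 24 dehydrocostus lactone
Product: 25 3-epizaluzanin C (3α-hydroxy)
Conditions: SeO2 (0.5 equiv), t-BuOOH (2 equiv), CH2Cl2, rt
Reagents that add atoms: selenium dioxide, O=[Se]=O; tert-butyl hydroperoxide, CC(C)(C)OO
Why: Riley allylic hydroxylation at C3' next to the C4'=C15' methylene from the convex α face, a known transformation of this lactone.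

**Step 14**
Reactants: 25
Product: 26 dehydrozaluzanin C
Conditions: Dess–Martin periodinane, CH2Cl2, 0 °C → rt
Reagents that add atoms: none
Why: Dess–Martin oxidation of the allylic alcohol to the exocyclic enone that serves as dienophile.

**Step 15**
Reactants: 23; 26
Product: 29 Diels–Alder adduct (Δ1(10); 2α-H; new bonds C14–C15' and C2–C4'), via silyl enol ether 27 (not isolated), via dienone 28 (not isolated)
Conditions: Me3SiOTf, Et3N, CH2Cl2, 0 °C, evaporation; then 26 (3 equiv), Pd(OAc)2 (1.1 equiv), MeCN, rt → 40 °C, argon
Reagents that add atoms: none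
Why: silylation at C2 (the only enolisable α-position) and Saegusa–Ito oxidation with divalent palladium give dienone 28, whose cisoid exocyclic diene C14=C10–C1=C2 adds in a Diels–Alder reaction to the exocyclic enone C4'=C15' of 26 (in excess, to outrun dimerisation of 28), with C14 joining the β-carbon C15' and C2 the α-carbon C4'; attack on the convex α face of 26 sets the spiro centre C4', and approach to the β face of 28 (anti to the C5–C6 bond) gives the transient 2α-H.

**Step 16**
Reactants: 29
Product: 30 target CNP0221188.1
Conditions: DBU (0.1 equiv), degassed toluene, 0 °C, argon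
Reagents that add atoms: none
Why: base-mediated 1,3-prototropic shift of the β,γ-unsaturated ketone to the conjugated enone through the C3 dienolate, the proton taken from the α face of C2 being returned within the ion pair to the α face of C10 (10α-H); catalytic base and short contact are used so that the γ-hydrogens of the product (H-5, H-10) are not exchanged.

**Compound list**
1 | glutaraldehyde (pentanedial) | O=CCCCC=O | starting material
2 | vinylmagnesium bromide | C=C[Mg]Br | starting material
3 | 6-vinyltetrahydropyran-2-ol (racemic lactol, anomer mixture) | C=CC1CCCC(O)O1 | intermediate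
4 | 1-(triphenylphosphoranylidene)propan-2-one | CC(=O)C=P(c1ccccc1)(c1ccccc1)c1ccccc1 | starting material
5 | (3E)-8-hydroxydeca-3,9-dien-2-one (racemic) | CC(=O)/C=C/CCCC(O)C=C | intermediate (not isolated)
6 | (3E)-8-(triethylsilyloxy)deca-3,9-dien-2-one (racemic) | CC(=O)/C=C/CCCC(O[Si](CC)(CC)CC)C=C | intermediate
7 | (3R,4S)-3,4-epoxy-8-(triethylsilyloxy)dec-9-en-2-one (both C-8 epimers) | CC(=O)[C@@H]1O[C@H]1CCCC(O[Si](CC)(CC)CC)C=C | intermediate
8 | (3R,4S)-3,4-epoxy-8-hydroxydec-9-en-2-one (both C-8 epimers) | CC(=O)[C@@H]1O[C@H]1CCCC(O)C=C | intermediate (not isolated)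
9 | (7S,8R)-7,8-epoxydec-1-ene-3,9-dione | CC(=O)[C@@H]1O[C@H]1CCCC(=O)C=C | intermediate
10 | (3Z,7S,8R)-7,8-epoxy-3,9-bis(triethylsilyloxy)deca-1,3,9-triene | C=C(O[Si](CC)(CC)CC)[C@@H]1O[C@H]1CC/C=C(\O[Si](CC)(CC)CC)C=C | intermediate (not isolated)
11 | 4β,10-bis(triethylsilyloxy)-11,12,13,14,15-pentanor-1β,5β-H-guai-9-en-6-one | O=C1CCC=C(O[Si](CC)(CC)CC)[C@H]2CC[C@H](O[Si](CC)(CC)CC)[C@@H]12 | intermediate
12 | methyl bromoacetate | COC(=O)CBr | starting material
13 | methyl 4β,10-bis(triethylsilyloxy)-6-oxo-13,14,15-trinor-1β,5β,7α-H-guai-9-en-12-oate | O=C1[C@H](CC(=O)OC)CC=C(O[Si](CC)(CC)CC)[C@H]2CC[C@H](O[Si](CC)(CC)CC)[C@@H]12 | intermediate (not isolated)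
14 | methyl 4β-hydroxy-6,10-dioxo-13,14,15-trinor-1β,5β,7α-H-guaian-12-oate | O=C1[C@H](CC(=O)OC)CCC(=O)[C@H]2CC[C@H](O)[C@@H]12 | intermediate
15 | methyl 4β,6α-dihydroxy-10-oxo-13,14,15-trinor-1β,5β,7α-H-guaian-12-oate | O[C@H]1[C@H](CC(=O)OC)CCC(=O)[C@H]2CC[C@H](O)[C@@H]12 | intermediate (not isolated)
16 | 4β-hydroxy-10-oxo-13,14,15-trinor-1β,5β,7α-H-guaian-12,6α-olide | O=C1C[C@@H]2CCC(=O)[C@H]3CC[C@H](O)[C@H]3[C@H]2O1 | intermediate
17 | 4,10-dioxo-13,14,15-trinor-1β,5β,7α-H-guaian-12,6α-olide | O=C1C[C@@H]2CCC(=O)[C@H]3CCC(=O)[C@H]3[C@H]2O1 | intermediate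
18 | 13-nor-1β,5β,7α-H-guaia-4(15),10(14)-dien-12,6α-olide | O=C1C[C@@H]2CCC(=C)[C@H]3CCC(=C)[C@H]3[C@H]2O1 | intermediate
19 | 13-(dimethylamino)-1β,5β,7α,11β-H-guaia-4(15),10(14)-dien-12,6α-olide (C-11 epimer drawn, not controlled) | O=C1[C@@H](CN(C)C)[C@@H]2CCC(=C)[C@H]3CCC(=C)[C@H]3[C@H]2O1 | intermediate (not isolated)
20 | 13-(trimethylammonio)-1β,5β,7α,11β-H-guaia-4(15),10(14)-dien-12,6α-olide iodide | O=C1[C@@H](C[N+](C)(C)C)[C@@H]2CCC(=C)[C@H]3CCC(=C)[C@H]3[C@H]2O1.[I-] | intermediate (not isolated)
21 | 1β,5β,7α-H-guaia-4(15),10(14),11(13)-trien-12,6α-olide (1,5-di-epi-dehydrocostus lactone) | O=C1C(=C)[C@@H]2CCC(=C)[C@H]3CCC(=C)[C@H]3[C@H]2O1 | intermediate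
22 | 3β-hydroxy-1β,5β,7α-H-guaia-4(15),10(14),11(13)-trien-12,6α-olide | O=C1C(=C)[C@@H]2CCC(=C)[C@H]3C[C@H](O)C(=C)[C@H]3[C@H]2O1 | intermediate
23 | 3-oxo-1β,5β,7α-H-guaia-4(15),10(14),11(13)-trien-12,6α-olide (1,5-di-epi-dehydrozaluzanin C) | O=C1C(=C)[C@@H]2CCC(=C)[C@H]3CC(=O)C(=C)[C@H]3[C@H]2O1 | intermediate
24 | dehydrocostus lactone | C=C1CC[C@@H]2[C@@H]([C@@H]3[C@H]1CCC3=C)OC(=O)C2=C | starting material
25 | 3-epizaluzanin C (3α-hydroxy) | C=C1CC[C@@H]2[C@@H]([C@@H]3[C@H]1C[C@@H](O)C3=C)OC(=O)C2=C | intermediate
26 | dehydrozaluzanin C | C=C1CC[C@@H]2[C@@H]([C@@H]3[C@H]1CC(=O)C3=C)OC(=O)C2=C | intermediate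
27 | 3-(trimethylsilyloxy)-1β,5β,7α-H-guaia-2,4(15),10(14),11(13)-tetraen-12,6α-olide | O=C1C(=C)[C@@H]2CCC(=C)[C@H]3C=C(O[Si](C)(C)C)C(=C)[C@H]3[C@H]2O1 | intermediate (not isolated)
28 | 3-oxo-5β,7α-H-guaia-1,4(15),10(14),11(13)-tetraen-12,6α-olide | O=C1C(=C)[C@@H]2CCC(=C)C3=CC(=O)C(=C)[C@H]3[C@H]2O1 | intermediate (not isolated)
29 | Diels–Alder adduct: spiro dimer with Δ1(10) and 2α-H (C-2 on the α face of C-4' of the lower unit) | C=C1C(=O)[C@@H]2C3=C(CC[C@H]4C(=C)C(=O)O[C@@H]4[C@H]13)CC[C@]21C(=O)C[C@H]2C(=C)CC[C@H]3C(=C)C(=O)O[C@@H]3[C@H]21 | intermediate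
30 | CNP0221188.1 | C=C1C(=O)C2=C3[C@H](CC[C@H]4C(=C)C(=O)O[C@@H]4[C@H]13)CC[C@]21C(=O)C[C@H]2C(=C)CC[C@H]3C(=C)C(=O)O[C@@H]3[C@H]21 | target

**Count**
Total steps: 16. Longest linear sequence: 14 steps (steps 1–12, 15 and 16); the lower unit takes 2 steps (13 and 14).

**Steps most likely to fail**

1. Step 5. What may go wrong: capture of the silyloxyallyl cation stalls after the first C–C bond (C1–C5), so the seven-membered ring does not close, or the silyl-activated epoxide rearranges by hydride shift before it is captured. Fallback (stepwise annulation in place of the cycloaddition): it sets out from 10. The reaction is stopped after the first bond and worked up with water, which should give the acetyl acryloyl cyclopentane F1. Et3SiOTf and Et3N at −78 °C convert the methyl ketone of F1 into the enol silane F2 (the methine next to the vinyl ketone is slower to silylate). An intramolecular Mukaiyama–Michael addition (HNTf2 0.05 equiv, CH2Cl2, −78 °C, 7-endo-trig, silyl transfer to the enone oxygen) then closes C7–C8 and comes back to the route at 11.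

2. Step 15. What may go wrong: self-cycloaddition of dienone 28, which is diene and dienophile in one molecule, in competition with the cross reaction; low facial selectivity; air oxidation of the dienol of the adduct. Fallback (the enone of the upper unit is removed before the cycloaddition): it sets out from 27. Saegusa–Ito oxidation without 26, followed at once by Luche reduction (NaBH4, CeCl3·7H2O, MeOH, −78 °C), should give the dienol F3, which can act only as a diene and whose 3α-hydroxyl shields the α face. A thermal or Me2AlCl-promoted Diels–Alder reaction of the dienol F3 with 26 gives the adduct alcohol F4, and Dess–Martin oxidation of the adduct alcohol F4 comes back to the route at 29.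

3. Step 16. What may go wrong: proton return to the wrong face of C10 (poor facial selectivity), or exchange at C5 on long contact with base. Fallback (reagent control in place of substrate control): it sets out from 29 and comes back at 30 without any new compound (F0). The shift is run as proton-transfer catalysis with a bifunctional cinchona alkaloid base (6'-hydroxy quinidine- or quinine-derived, 10 mol %, CH2Cl2, −20 °C). This is a known method for β,γ- to α,β-unsaturated carbonyl isomerisation; its two pseudoenantiomeric catalysts address either face of C10, and it is too weakly basic to touch H-5.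

**Further compounds**
F1 | step 5 | 1-acryloyl-5-acetyl-4β-(triethylsilyloxy)cyclopentane (guaiane numbering; 1β,5β-H) | C=CC(=O)[C@H]1CC[C@H](O[Si](CC)(CC)CC)[C@H]1C(C)=O
F2 | step 5 | 6-triethylsilyl enol ether of F1 | C=CC(=O)[C@H]1CC[C@H](O[Si](CC)(CC)CC)[C@H]1C(=C)O[Si](CC)(CC)CC
F3 | step 15 | 3α-hydroxy-5β,7α-H-guaia-1,4(15),10(14),11(13)-tetraen-12,6α-olide | O=C1C(=C)[C@@H]2CCC(=C)C3=C[C@@H](O)C(=C)[C@H]3[C@H]2O1
F4 | step 15 | 3α-hydroxy Diels–Alder adduct (Δ1(10); 2α-H) | C=C1[C@H](O)[C@@H]2C3=C(CC[C@H]4C(=C)C(=O)O[C@@H]4[C@H]13)CC[C@]21C(=O)C[C@H]2C(=C)CC[C@H]3C(=C)C(=O)O[C@@H]3[C@H]21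
F0 | step 16 | none | none
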